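The ten-membered carbocycle is cut at C10–C1 (ring numbering: C1 methyl-bearing alkene carbon, C4 isopropyl-bearing carbon, C5 ester carbinol, C7 tertiary carbinol). Of the two sp2–sp3 ring bonds, C4–C5 abuts a stereocentre, whereas C1–C10 joins the diene to a plain CH2 group three bonds away from C7. One operation, hydroboration of a terminal C9=C10 alkene and intramolecular B-alkyl Suzuki–Miyaura coupling, therefore makes this bond and the ring while both alkene geometries and the syn-5,7-diol arrive finished. The precursor is an open-chain undeca-1,7,9-triene carrying the E-configured C1 dienyl iodide, the Z C3=C4 bond, a TBS ether at C5 and a TES ether at C7.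

Key step: step 12

Assumption: (R)-(−)-mevalonolactone is bought as the single enantiomer and propyne as its commercial THF solution.

The ring numbering C1–C10 of the target is also used for all open-chain compounds.

Structure check:
- The target is 5S,7S with C1=C2 E (trans in the ring) and C3=C4 Z (cis in the ring).
- The two oxygen substituents are syn along C4–C8.
- Compounds 18 and 20 carry exactly this arrangement.

Design points:
- **Source of C7.** C7 comes from (R)-mevalonolactone. Its CH2C(=O) arm becomes C8–C9 and its CH2CH2O arm becomes C6–C5. No bond at C7 is ever broken. The descriptor changes from R to S at step 11 only because the CIP ranking of the two arms swaps.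
- **Control at C5.** C5 is set by reagent control. C7 bears a methyl and a methylene group of nearly equal size, so a chelate-directed 1,3-syn hydride reduction would have no conformational bias to work with.
- **Order of events at the two chain ends.** Cp2Zr(H)Cl adds to a monosubstituted alkene about as readily as to an internal alkyne. The C9=C10 alkene is therefore made after the iodide. Until then C9 is a Weinreb amide, which the same zirconium hydride converts into the aldehyde needed for methylenation.
- **Protection at C7.** C7 carries a triethylsilyl ether rather than a trimethylsilyl ether. It has to survive Swern conditions, an organomagnesium reagent, zirconium hydride and warm aqueous carbonate.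

Step 1
Reactants: 1 (R)-mevalonolactone
Product: 2 (3R)-3,5-dihydroxy-N-methoxy-N,3-dimethylpentanamide
Conditions: MeNH(OMe)·HCl (3 equiv), AlMe3 (3 equiv), CH2Cl2, 0 °C to rt; aq. KNaC4H4O6
Reagents that add atoms: N,O-dimethylhydroxylamine hydrochloride, CNOC.Cl
Why: Weinreb aminolysis of a lactone, in which the aluminium amide attacks the only carbonyl group (C9), frees the C5 hydroxyl group and touches no bond at C7, so that this stereocentre is taken unchanged from the chiral pool.

Step 2
Reactants: 2 (3R)-3,5-dihydroxy-N-methoxy-N,3-dimethylpentanamide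
Product: 3 (3R)-N-methoxy-N,3-dimethyl-3,5-bis(triethylsilyloxy)pentanamide
Conditions: Et3SiOTf (2.5 equiv), 2,6-lutidine, CH2Cl2, −78 to 0 °C
Reagents that add atoms: triethylsilyl trifluoromethanesulfonate, CC[Si](CC)(CC)OS(=O)(=O)C(F)(F)F
Why: Silyl triflate silylation with a hindered pyridine base is strong enough for the tertiary C7 alcohol and, by capping the C5 hydroxyl group in the same operation, stops relactonisation.

Step 3
Reactants: 3 (3R)-N-methoxy-N,3-dimethyl-3,5-bis(triethylsilyloxy)pentanamide
Product: 4 (3R)-N-methoxy-N,3-dimethyl-5-oxo-3-(triethylsilyloxy)pentanamide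
Conditions: (COCl)2, DMSO, CH2Cl2, −78 to −35 °C; Et3N, −78 to 0 °C
Reagents that add atoms: none
Why: Swern oxidation applied directly to a silyl ether, in which the chlorosulfonium salt exchanges only with the unhindered primary triethylsilyl ether, so that the C5 aldehyde forms in one operation while the tertiary ether and the amide stay intact.

Step 4
Reactants: 5 3-methylbut-1-yne
Product: 7 (1Z)-2-bromo-1-iodo-3-methylbut-1-ene, via alkenyldibromoborane 6 (not isolated)
Conditions: BBr3, CH2Cl2, −78 °C; NaOAc, then ICl, −78 to 0 °C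
Reagents that add atoms: boron tribromide, BrB(Br)Br; iodine monochloride, ClI
Why: Bromoboration of a terminal alkyne is a syn addition that puts bromine on the substituted carbon (C4) and boron on C3, and ipso-iododeboronation of the acetate-complexed borane goes with retention, which fixes the cis relation of the two halogens.

Step 5
Reactants: 7 (1Z)-2-bromo-1-iodo-3-methylbut-1-ene; 8 propyne
Product: 9 (4Z)-5-bromo-6-methylhept-4-en-2-yne
Conditions: PdCl2(PPh3)2 (cat.), CuI (cat.), Et3N, THF, 0 °C to rt
Reagents that add atoms: none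
Why: Sonogashira coupling, in which oxidative addition takes the weaker and less hindered C3–I bond and not the C4–Br bond flanked by isopropyl, with retention of the alkene geometry.

Step 6
Reactants: 9 (4Z)-5-bromo-6-methylhept-4-en-2-yne; 4 (3R)-N-methoxy-N,3-dimethyl-5-oxo-3-(triethylsilyloxy)pentanamide
Product: 12 (3R,5RS,6Z)-5-hydroxy-N-methoxy-N,3-dimethyl-6-(propan-2-yl)-3-(triethylsilyloxy)dec-6-en-8-ynamide (both C5 epimers), via alkenyllithium 10 (not isolated), via alkenylmagnesium bromide 11 (not isolated)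
Conditions: 9, t-BuLi (2 equiv), Et2O, −78 °C; MgBr2·OEt2, −78 °C; 4, −78 to −40 °C; aq. NH4Cl
Reagents that add atoms: none
Why: Bromine–lithium exchange with retention, transmetalation to the milder Grignard reagent and 1,2-addition, in which the aldehyde reacts at low temperature in preference to the Weinreb amide, the C3=C4 geometry is kept, and the new C5 carbinol is formed without control because step 7 erases it.

Step 7
Reactants: 12 (3R,5RS,6Z)-5-hydroxy-N-methoxy-N,3-dimethyl-6-(propan-2-yl)-3-(triethylsilyloxy)dec-6-en-8-ynamide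
Product: 13 (3R,6Z)-N-methoxy-N,3-dimethyl-5-oxo-6-(propan-2-yl)-3-(triethylsilyloxy)dec-6-en-8-ynamide
Conditions: Dess–Martin periodinane, NaHCO3, CH2Cl2, 0 °C to rt
Reagents that add atoms: none
Why: Dess–Martin oxidation is neutral and fast for allylic alcohols, so both C5 epimers converge on one enone without movement of the Z alkene or loss of the β-silyloxy group.

Step 8
Reactants: 13 (3R,6Z)-N-methoxy-N,3-dimethyl-5-oxo-6-(propan-2-yl)-3-(triethylsilyloxy)dec-6-en-8-ynamide
Product: 14 (3R,5S,6Z)-5-hydroxy-N-methoxy-N,3-dimethyl-6-(propan-2-yl)-3-(triethylsilyloxy)dec-6-en-8-ynamide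
Conditions: (R)-2-methyl-CBS-oxazaborolidine (0.3 equiv), catecholborane, toluene/CH2Cl2, −78 °C; MeOH, pH 7 buffer
Reagents that add atoms: none
Why: Corey–Bakshi–Shibata reduction, in which the ketone binds to the oxazaborolidine boron anti to its larger α-branched alkenyl arm (C4) and the coordinated borane delivers hydride to one face, which with the (R)-catalyst should give 5S, while catecholborane at this temperature leaves alkyne and amide alone.

Step 9
Reactants: 14 (3R,5S,6Z)-5-hydroxy-N-methoxy-N,3-dimethyl-6-(propan-2-yl)-3-(triethylsilyloxy)dec-6-en-8-ynamide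
Product: 15 (3R,5S,6Z)-5-(tert-butyldimethylsilyloxy)-N-methoxy-N,3-dimethyl-6-(propan-2-yl)-3-(triethylsilyloxy)dec-6-en-8-ynamide
Conditions: t-BuMe2SiOTf, 2,6-lutidine, CH2Cl2, −78 to 0 °C
Reagents that add atoms: tert-butyldimethylsilyl trifluoromethanesulfonate, CC(C)(C)[Si](C)(C)OS(=O)(=O)C(F)(F)F
Why: Silyl triflate silylation protects the hindered allylic C5 alcohol without acid or strong base, which removes the risks of lactonisation onto C9 and of furan formation from the Z-enynol.

Step 10
Reactants: 15 (3R,5S,6Z)-5-(tert-butyldimethylsilyloxy)-N-methoxy-N,3-dimethyl-6-(propan-2-yl)-3-(triethylsilyloxy)dec-6-en-8-ynamide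
Product: 17 (3R,5S,6Z,8E)-5-(tert-butyldimethylsilyloxy)-9-iodo-3-methyl-6-(propan-2-yl)-3-(triethylsilyloxy)deca-6,8-dienal, via bis-zirconocene adduct 16 (not isolated)
Conditions: Cp2Zr(H)Cl (4.5 equiv), THF, rt to 40 °C, dark; I2, THF, −78 to 0 °C; aq. Na2S2O3/NaHCO3
Reagents that add atoms: iodine, II
Why: Two known reactions of Cp2Zr(H)Cl run side by side, namely syn hydrozirconation of the methyl-capped alkyne with zirconium on the less hindered C1 (excess hydride equilibrates regioisomers towards it) followed by iodinolysis with retention to the E iodide, and reduction of the Weinreb amide to a stable zirconium hemiaminal that releases the C9 aldehyde only on work-up, with no monosubstituted alkene yet present to compete for the hydride.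

Step 11
Reactants: 17 (3R,5S,6Z,8E)-5-(tert-butyldimethylsilyloxy)-9-iodo-3-methyl-6-(propan-2-yl)-3-(triethylsilyloxy)deca-6,8-dienal
Product: 18 (4S,6S,7Z,9E)-6-(tert-butyldimethylsilyloxy)-10-iodo-4-methyl-7-(propan-2-yl)-4-(triethylsilyloxy)undeca-1,7,9-triene
Conditions: Ph3PCH3Br, KN(SiMe3)2, THF, 0 °C; 17, −78 °C to rt
Reagents that add atoms: methyltriphenylphosphonium bromide, C[P+](c1ccccc1)(c1ccccc1)c1ccccc1.[Br-]
Why: Wittig methylenation with the non-stabilised ylide turns the C9 aldehyde into the C9=C10 alkene faster than the C7 silyloxy group can be eliminated, and ylides do not attack alkenyl iodides.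

Step 12
Reactants: 18 (4S,6S,7Z,9E)-6-(tert-butyldimethylsilyloxy)-10-iodo-4-methyl-7-(propan-2-yl)-4-(triethylsilyloxy)undeca-1,7,9-triene
Product: 20 (1E,3Z,5S,7S)-5-(tert-butyldimethylsilyloxy)-1,7-dimethyl-4-(propan-2-yl)-7-(triethylsilyloxy)cyclodeca-1,3-diene, via B-alkyl-9-BBN borane 19 (not isolated)
Conditions: 9-BBN-H (1.5 equiv), THF, rt; then syringe-pump addition to PdCl2(dppf) (0.2 equiv), AsPh3 (0.2 equiv), Cs2CO3 (3 equiv), degassed DMF/THF/H2O, 50 °C, final concentration about 1 mM
Reagents that add atoms: none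
Why: 9-BBN-H adds anti-Markovnikov to the C9=C10 bond and puts boron on C10 to give 19. Zerovalent palladium, formed in situ from PdCl2(dppf), inserts into the C1–I bond with retention, the base-activated borate passes its primary C10 alkyl group to palladium, and reductive elimination forms C10–C1. The closest known reaction type is the B-alkyl Suzuki–Miyaura macrocyclisation, which is established for carbocycles of twelve and more members and is used here unchanged at ring size ten. The ten-membered ring closes end to end, C10 terminus onto C1 terminus, by way of an eleven-membered palladacycle. No stereocentre is created, since C5, C7 and the Z C3=C4 bond are spectators and the E geometry at C1=C2 follows from retention in both organometallic steps. Two selectivities are needed: boron must go only to the monosubstituted alkene, which the bulk of 9-BBN secures because the other two C=C bonds are trisubstituted and conjugated, and the chain must find its own end before a second molecule, which is helped by slow addition, by the ring-cis C3=C4 bond and by the fully substituted C7 (Thorpe–Ingold effect), while dppf and AsPh3 favour reductive elimination over β-hydride elimination.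

Step 13
Reactants: 20 (1E,3Z,5S,7S)-5-(tert-butyldimethylsilyloxy)-1,7-dimethyl-4-(propan-2-yl)-7-(triethylsilyloxy)cyclodeca-1,3-diene
Product: 21 (1E,3Z,5S,7S)-1,7-dimethyl-4-(propan-2-yl)cyclodeca-1,3-diene-5,7-diol
Conditions: Bu4NF, THF, rt to 40 °C
Reagents that add atoms: none
Why: Fluoride-driven desilylation removes both silyl ethers under non-acidic conditions, which avoids ionisation of the dienylic C5–O bond and transannular reactions of the cyclodecadiene.

Step 14
Reactants: 22 4-hydroxybenzoic acid
Product: 24 4-(tert-butyldimethylsilyloxy)benzoic acid, via bis-silyl derivative 23 (not isolated)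
Conditions: t-BuMe2SiCl (2.2 equiv), imidazole, DMF, rt; then AcOH/THF/H2O, rt
Reagents that add atoms: tert-butyldimethylsilyl chloride, CC(C)(C)[Si](C)(C)Cl
Why: Exhaustive silylation followed by selective hydrolysis works because the silyl ester is far more labile to aqueous acid than the aryl silyl ether, so that only the phenol stays protected.

Step 15
Reactants: 21 (1E,3Z,5S,7S)-1,7-dimethyl-4-(propan-2-yl)cyclodeca-1,3-diene-5,7-diol; 24 4-(tert-butyldimethylsilyloxy)benzoic acid
Product: 25 (1E,3Z,5S,7S)-7-hydroxy-1,7-dimethyl-4-(propan-2-yl)cyclodeca-1,3-dien-5-yl 4-(tert-butyldimethylsilyloxy)benzoate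
Conditions: EDC·HCl, DMAP (0.5 equiv), CH2Cl2, 0 °C to rt
Reagents that add atoms: none
Why: Steglich esterification acylates the secondary allylic C5 alcohol, whereas the tertiary C7 alcohol is too hindered to react, and the C5–O bond is not broken, so 5S is retained.

Step 16
Reactants: 25 (1E,3Z,5S,7S)-7-hydroxy-1,7-dimethyl-4-(propan-2-yl)cyclodeca-1,3-dien-5-yl 4-(tert-butyldimethylsilyloxy)benzoate
Product: 26 (1E,3Z,5S,7S)-7-hydroxy-1,7-dimethyl-4-(propan-2-yl)cyclodeca-1,3-dien-5-yl 4-hydroxybenzoate (CNP0130127.1)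
Conditions: Bu4NF, AcOH, THF, 0 °C
Reagents that add atoms: none
Why: Fluoride cleaves the aryl silyl ether, the most labile Si–O bond in the molecule, and acetic acid buffers the medium so that the benzoate neither migrates nor hydrolyses.

Compound list
1 | (R)-mevalonolactone, (4R)-4-hydroxy-4-methyloxan-2-one | C[C@@]1(O)CCOC(=O)C1 | starting material
2 | (3R)-3,5-dihydroxy-N-methoxy-N,3-dimethylpentanamide | CON(C)C(=O)C[C@](C)(O)CCO | intermediate
3 | (3R)-N-methoxy-N,3-dimethyl-3,5-bis(triethylsilyloxy)pentanamide | CON(C)C(=O)C[C@](C)(O[Si](CC)(CC)CC)CCO[Si](CC)(CC)CC | intermediate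
4 | (3R)-N-methoxy-N,3-dimethyl-5-oxo-3-(triethylsilyloxy)pentanamide | CON(C)C(=O)C[C@](C)(O[Si](CC)(CC)CC)CC=O | intermediate
5 | 3-methylbut-1-yne | CC(C)C#C | starting material
6 | dibromo[(1Z)-2-bromo-3-methylbut-1-en-1-yl]borane (B cis to Br) | BrB(Br)/C=C(\Br)C(C)C | intermediate
7 | (1Z)-2-bromo-1-iodo-3-methylbut-1-ene (I cis to Br) | I/C=C(\Br)C(C)C | intermediate
8 | propyne | CC#C | starting material
9 | (4Z)-5-bromo-6-methylhept-4-en-2-yne (Br cis to propynyl) | CC#C/C=C(\Br)C(C)C | intermediate
10 | [(3E)-2-methylhept-3-en-5-yn-3-yl]lithium (Li cis to propynyl) | CC#C/C=C(\[Li])C(C)C | intermediate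
11 | bromo[(3Z)-2-methylhept-3-en-5-yn-3-yl]magnesium (Mg cis to propynyl) | CC#C/C=C(\[Mg]Br)C(C)C | intermediate
12 | (3R,5RS,6Z)-5-hydroxy-N-methoxy-N,3-dimethyl-6-(propan-2-yl)-3-(triethylsilyloxy)dec-6-en-8-ynamide, both C5 epimers | CON(C)C(=O)C[C@](C)(O[Si](CC)(CC)CC)CC(O)/C(C(C)C)=C\C#CC | intermediate
13 | (3R,6Z)-N-methoxy-N,3-dimethyl-5-oxo-6-(propan-2-yl)-3-(triethylsilyloxy)dec-6-en-8-ynamide | CON(C)C(=O)C[C@](C)(O[Si](CC)(CC)CC)CC(=O)/C(C(C)C)=C\C#CC | intermediate
14 | (3R,5S,6Z)-5-hydroxy-N-methoxy-N,3-dimethyl-6-(propan-2-yl)-3-(triethylsilyloxy)dec-6-en-8-ynamide | CON(C)C(=O)C[C@](C)(O[Si](CC)(CC)CC)C[C@H](O)/C(C(C)C)=C\C#CC | intermediate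
15 | (3R,5S,6Z)-5-(tert-butyldimethylsilyloxy)-N-methoxy-N,3-dimethyl-6-(propan-2-yl)-3-(triethylsilyloxy)dec-6-en-8-ynamide | CON(C)C(=O)C[C@](C)(O[Si](CC)(CC)CC)C[C@H](O[Si](C)(C)C(C)(C)C)/C(C(C)C)=C\C#CC | intermediate
16 | bis-zirconocene adduct: C1 dienyl-ZrCp2Cl (E) and C9 O-zirconated hemiaminal (cyclopentadienyl rings written sigma-bonded) | CON(C)C(O[Zr](Cl)(C1C=CC=C1)C1C=CC=C1)C[C@](C)(O[Si](CC)(CC)CC)C[C@H](O[Si](C)(C)C(C)(C)C)/C(C(C)C)=C\C=C(/C)[Zr](Cl)(C1C=CC=C1)C1C=CC=C1 | intermediate
17 | (3R,5S,6Z,8E)-5-(tert-butyldimethylsilyloxy)-9-iodo-3-methyl-6-(propan-2-yl)-3-(triethylsilyloxy)deca-6,8-dienal | O=CC[C@](C)(O[Si](CC)(CC)CC)C[C@H](O[Si](C)(C)C(C)(C)C)/C(C(C)C)=C\C=C(/C)I | intermediate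
18 | (4S,6S,7Z,9E)-6-(tert-butyldimethylsilyloxy)-10-iodo-4-methyl-7-(propan-2-yl)-4-(triethylsilyloxy)undeca-1,7,9-triene | C=CC[C@](C)(O[Si](CC)(CC)CC)C[C@H](O[Si](C)(C)C(C)(C)C)/C(C(C)C)=C\C=C(/C)I | intermediate
19 | 9-[(4S,6S,7Z,9E)-6-(tert-butyldimethylsilyloxy)-10-iodo-4-methyl-7-(propan-2-yl)-4-(triethylsilyloxy)undeca-7,9-dien-1-yl]-9-borabicyclo[3.3.1]nonane | B1(C2CCCC1CCC2)CCC[C@](C)(O[Si](CC)(CC)CC)C[C@H](O[Si](C)(C)C(C)(C)C)/C(C(C)C)=C\C=C(/C)I | intermediate
20 | (1E,3Z,5S,7S)-5-(tert-butyldimethylsilyloxy)-1,7-dimethyl-4-(propan-2-yl)-7-(triethylsilyloxy)cyclodeca-1,3-diene | C/C1=C\C=C(\C(C)C)[C@@H](O[Si](C)(C)C(C)(C)C)C[C@@](C)(O[Si](CC)(CC)CC)CCC1 | intermediate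
21 | (1E,3Z,5S,7S)-1,7-dimethyl-4-(propan-2-yl)cyclodeca-1,3-diene-5,7-diol | C/C1=C\C=C(\C(C)C)[C@@H](O)C[C@@](C)(O)CCC1 | intermediate
22 | 4-hydroxybenzoic acid | OC(=O)c1ccc(O)cc1 | starting material
23 | tert-butyldimethylsilyl 4-(tert-butyldimethylsilyloxy)benzoate | CC(C)(C)[Si](C)(C)OC(=O)c1ccc(O[Si](C)(C)C(C)(C)C)cc1 | intermediate
24 | 4-(tert-butyldimethylsilyloxy)benzoic acid | OC(=O)c1ccc(O[Si](C)(C)C(C)(C)C)cc1 | intermediate
25 | (1E,3Z,5S,7S)-7-hydroxy-1,7-dimethyl-4-(propan-2-yl)cyclodeca-1,3-dien-5-yl 4-(tert-butyldimethylsilyloxy)benzoate | C/C1=C\C=C(\C(C)C)[C@@H](OC(=O)c2ccc(O[Si](C)(C)C(C)(C)C)cc2)C[C@@](C)(O)CCC1 | intermediate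
26 | (1E,3Z,5S,7S)-7-hydroxy-1,7-dimethyl-4-(propan-2-yl)cyclodeca-1,3-dien-5-yl 4-hydroxybenzoate | C/C1=C\C=C(\C(C)C)[C@@H](OC(=O)c2ccc(O)cc2)C[C@@](C)(O)CCC1 | target

Total step count: 16
Longest linear sequence: 13 steps (steps 1–3, 6–13, 15 and 16, from 1)

Steps most likely to fail

Step 12.
- What may go wrong: transmetalation and ring closure may be slower than intermolecular coupling, protodeboronation or β-hydride elimination. The chain would then oligomerise or end up reduced instead of cyclising.
- Fallback: the same bond is made with an organozinc in place of the organoboron and without aqueous base. It sets out from 18 and comes back at 20. Hydroboration to 19 as before and oxidation with NaBO3·4H2O should give the primary alcohol F1. Appel iodination (I2, PPh3, imidazole, CH2Cl2) should convert it into the primary alkyl iodide F2. Activated Zn dust in THF/DMA inserts only into the sp3 C–I bond and should give the alkylzinc iodide F3. F3 is added slowly to PdCl2(dppf) in THF for an intramolecular Negishi coupling, which leads to 20.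

Step 10.
- What may go wrong: the two zirconium hydride reactions may not keep pace. Possible outcomes are incomplete hydrozirconation, placement of zirconium at C2, or over-reduction at C9.
- Fallback: the two tasks are separated and an alkyne-selective hydrometalation is used. It sets out from 15 and comes back at 18. Reduction of the Weinreb amide with i-Bu2AlH (THF, −78 °C) should give the enynal F4. Wittig methylenation should give the dienyne F5. Copper-catalysed syn-hydroboration (B2pin2, CuCl, P(p-tolyl)3, NaOt-Bu, MeOH, THF) adds to the conjugated alkyne and leaves an unactivated alkene alone, and it should give the dienylboronate F6 with boron on C1. NaOH followed by I2 (THF/H2O, 0 °C) replaces boron by iodine with retention and leads to 18.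

Step 8.
- What may go wrong: facial discrimination may be poor, because the neopentyl-like C6 arm may rival the alkenyl arm in effective size at the catalyst.
- Fallback: the stereocentre is corrected rather than induced. It sets out from 12 and comes back at 14, and steps 7 and 8 are then left out. The C5 epimers of 12 are diastereomers and are separated by chromatography into 14 and the 5R alcohol F7. Mitsunobu inversion of F7 (4-nitrobenzoic acid, PPh3, DIAD, THF, 0 °C) should give the 5S 4-nitrobenzoate F8. Methanolysis (K2CO3, MeOH, 0 °C) leads to 14.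

Further compounds
F1 | step 12 | (4S,6S,7Z,9E)-6-(tert-butyldimethylsilyloxy)-10-iodo-4-methyl-7-(propan-2-yl)-4-(triethylsilyloxy)undeca-7,9-dien-1-ol | OCCC[C@](C)(O[Si](CC)(CC)CC)C[C@H](O[Si](C)(C)C(C)(C)C)/C(C(C)C)=C\C=C(/C)I
F2 | step 12 | (4S,6S,7Z,9E)-6-(tert-butyldimethylsilyloxy)-1,10-diiodo-4-methyl-7-(propan-2-yl)-4-(triethylsilyloxy)undeca-7,9-diene | ICCC[C@](C)(O[Si](CC)(CC)CC)C[C@H](O[Si](C)(C)C(C)(C)C)/C(C(C)C)=C\C=C(/C)I
F3 | step 12 | [(4S,6S,7Z,9E)-6-(tert-butyldimethylsilyloxy)-10-iodo-4-methyl-7-(propan-2-yl)-4-(triethylsilyloxy)undeca-7,9-dien-1-yl]zinc iodide | I[Zn]CCC[C@](C)(O[Si](CC)(CC)CC)C[C@H](O[Si](C)(C)C(C)(C)C)/C(C(C)C)=C\C=C(/C)I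
F4 | step 10 | (3R,5S,6Z)-5-(tert-butyldimethylsilyloxy)-3-methyl-6-(propan-2-yl)-3-(triethylsilyloxy)dec-6-en-8-ynal | O=CC[C@](C)(O[Si](CC)(CC)CC)C[C@H](O[Si](C)(C)C(C)(C)C)/C(C(C)C)=C\C#CC
F5 | step 10 | (4S,6S,7Z)-6-(tert-butyldimethylsilyloxy)-4-methyl-7-(propan-2-yl)-4-(triethylsilyloxy)undeca-1,7-dien-9-yne | C=CC[C@](C)(O[Si](CC)(CC)CC)C[C@H](O[Si](C)(C)C(C)(C)C)/C(C(C)C)=C\C#CC
F6 | step 10 | 2-[(2Z,4Z,6S,8S)-6-(tert-butyldimethylsilyloxy)-8-methyl-5-(propan-2-yl)-8-(triethylsilyloxy)undeca-2,4,10-trien-2-yl]-4,4,5,5-tetramethyl-1,3,2-dioxaborolane | C=CC[C@](C)(O[Si](CC)(CC)CC)C[C@H](O[Si](C)(C)C(C)(C)C)/C(C(C)C)=C\C=C(/C)B1OC(C)(C)C(C)(C)O1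
F7 | step 8 | (3R,5R,6Z)-5-hydroxy-N-methoxy-N,3-dimethyl-6-(propan-2-yl)-3-(triethylsilyloxy)dec-6-en-8-ynamide | CON(C)C(=O)C[C@](C)(O[Si](CC)(CC)CC)C[C@@H](O)/C(C(C)C)=C\C#CC
F8 | step 8 | (3R,5S,6Z)-1-[methoxy(methyl)amino]-3-methyl-1-oxo-6-(propan-2-yl)-3-(triethylsilyloxy)dec-6-en-8-yn-5-yl 4-nitrobenzoate | CON(C)C(=O)C[C@](C)(O[Si](CC)(CC)CC)C[C@H](OC(=O)c1ccc(cc1)[N+](=O)[O-])/C(C(C)C)=C\C#CC
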